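**Retrosynthetic overview**
- Target 8 comes from methyl ether 6 by O-demethylation with BBr3, a bromide-based reagent, so any halide exchange at the pyrimidine C2–Br is degenerate.
- 6 is disconnected at the indole C3–pyrimidine C5 biaryl bond: copper-catalysed C–H arylation of unfunctionalised 6-bromo-4-methoxy-1H-indole (5) by pyrimidin-5-yl(mesityl)iodonium triflate 4.
- 4 comes from 2-bromopyrimidin-4-amine (1) by C5 iodination and oxidation/arylation at iodine. No ring is built in the route: the pyrimidine and the indole are bought intact and only joined.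
- Enabling feature: indole C3 is the β-carbon of the N1–C2=C3 enamine of the pyrrole ring, its one strongly nucleophilic C–H. Pyrimidine C5 is the only ring carbon not bonded to a ring nitrogen and lies ortho to the C4 amino group, so it alone accepts iodine and then carries the trivalent-iodine leaving group. This nucleophile/electrophile pairing never touches either C–Br bond.

Key step: step 3

Assumption: 2-bromopyrimidin-4-amine (1) and 6-bromo-4-methoxy-1H-indole (5) are taken as catalogue compounds, and the biaryl axis of the target, which carries no stereodescriptor, is treated as freely rotating.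

Step 1
Reactants: 1 2-bromopyrimidin-4-amine
Product: 2 2-bromo-5-iodopyrimidin-4-amine
Conditions: NIS (1.1 equiv), DMF, 60 °C, dark
Reagents that add atoms: N-iodosuccinimide O=C1CCC(=O)N1I
Why: Electrophilic aromatic iodination (SEAr); C5 is the only carbon of 1 not attached to a ring nitrogen and is ortho to the C4 amino donor, so iodine should enter there alone, as in the standard C5 iodination of 2-halopyrimidin-4-amines.

Step 2
Reactants: 2 2-bromo-5-iodopyrimidin-4-amine
Product: 4 (4-amino-2-bromopyrimidin-5-yl)(2,4,6-trimethylphenyl)iodonium trifluoromethanesulfonate, via hydroxy(triflyloxy)iodane 3 (not isolated)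
Conditions: mCPBA (1.1 equiv), TfOH (3 equiv), CH2Cl2, 0 to 40 °C; then mesitylene (1.1 equiv), 0 °C to rt; aq NaHCO3 wash, Et2O trituration
Reagents that add atoms: meta-chloroperoxybenzoic acid OOC(=O)c1cccc(Cl)c1 (its oxygen stays only in intermediate 3); trifluoromethanesulfonic acid OS(=O)(=O)C(F)(F)F; mesitylene Cc1cc(C)cc(C)c1
Why: One-pot oxidation/arylation synthesis of unsymmetrical diaryliodonium triflates, a reaction type established for iodopyridines and other N-heteroaryl iodides; in TfOH the aminopyrimidine is N-protonated and thereby shielded from the peracid while iodine is oxidised to the trivalent species 3, which then substitutes mesitylene by SEAr.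

Step 3
Reactants: 4 (4-amino-2-bromopyrimidin-5-yl)(2,4,6-trimethylphenyl)iodonium trifluoromethanesulfonate; 5 6-bromo-4-methoxy-1H-indole
Product: 6 2-bromo-5-(6-bromo-4-methoxy-1H-indol-3-yl)pyrimidin-4-amine
Conditions: Cu(OTf)2 (10 mol %), 2,6-di-tert-butylpyridine (1.2 equiv), CH2Cl2 or DCE, 35–50 °C, N2; filtration through silica
Reagents that add atoms: none
Why: Cu(OTf)2 is reduced in the flask by the indole to monovalent copper, which inserts into the iodonium C–I bond of 4 on the less hindered pyrimidinyl side (the mesityl group with two ortho methyls stays on iodine and leaves as iodomesitylene) to give a strongly electrophilic pyrimidin-5-yl trivalent copper triflate; indole 5 attacks it through C3, the hindered pyridine base removes the C3 proton, and reductive elimination forms the indole C3–pyrimidine C5 bond and returns monovalent copper. The closest known reaction type is the Cu(OTf)2-catalysed C3–H arylation of N–H indoles with aryl(mesityl)iodonium triflates, an electrophilic Friedel–Crafts-type C–H arylation. No ring is closed and no stereocentre is created; the new biaryl axis is not configurationally stable. The step needs C3 selectivity over N1, C2, C5 and C7: C3 is the β-carbon of the N1–C2=C3 enamine, the free N–H carries no acyl group that would steer the metal to C2, the anisole-type carbons C5 and C7 are far less nucleophilic and each sits next to the C6 bromine, and without strong base N1 is not arylated. It also needs both C–Br bonds to survive, which the copper/iodonium couple should secure because monovalent copper at 35–50 °C inserts into the hypervalent C–I bond but not into aryl or 2-pyrimidinyl bromides.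

Step 4
Reactants: 6 2-bromo-5-(6-bromo-4-methoxy-1H-indol-3-yl)pyrimidin-4-amine
Product: 8 3-(4-amino-2-bromopyrimidin-5-yl)-6-bromo-1H-indol-4-ol, via aryloxydibromoborane 7 (not isolated)
Conditions: BBr3 (5 equiv), CH2Cl2, −78 to 0 °C; then ice-water
Reagents that add atoms: boron tribromide BrB(Br)Br (boron and bromine stay only in intermediate 7)
Why: Lewis-acid aryl methyl ether cleavage; BBr3 coordinates the methoxy oxygen, bromide removes the methyl group by SN2 to give borate 7, and water hydrolyses the O–B bond, while excess reagent covers the basic nitrogens and bromide cannot scramble the C2 halogen.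

**Compound list**
1 | 2-bromopyrimidin-4-amine | Nc1ccnc(Br)n1 | starting material
2 | 2-bromo-5-iodopyrimidin-4-amine | Nc1nc(Br)ncc1I | intermediate
3 | (4-amino-2-bromopyrimidin-5-yl)(hydroxy)(trifluoromethylsulfonyloxy)-λ3-iodane | Nc1nc(Br)ncc1I(O)OS(=O)(=O)C(F)(F)F | intermediate
4 | (4-amino-2-bromopyrimidin-5-yl)(2,4,6-trimethylphenyl)iodonium trifluoromethanesulfonate | Nc1nc(Br)ncc1[I+]c1c(C)cc(C)cc1C.[O-]S(=O)(=O)C(F)(F)F | intermediate
5 | 6-bromo-4-methoxy-1H-indole | COc1cc(Br)cc2[nH]ccc12 | starting material
6 | 2-bromo-5-(6-bromo-4-methoxy-1H-indol-3-yl)pyrimidin-4-amine | COc1cc(Br)cc2[nH]cc(-c3cnc(Br)nc3N)c12 | intermediate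
7 | dibromo{[3-(4-amino-2-bromopyrimidin-5-yl)-6-bromo-1H-indol-4-yl]oxy}borane | BrB(Br)Oc1cc(Br)cc2[nH]cc(-c3cnc(Br)nc3N)c12 | intermediate
8 | 3-(4-amino-2-bromopyrimidin-5-yl)-6-bromo-1H-indol-4-ol | Nc1nc(Br)ncc1-c1c[nH]c2cc(Br)cc(O)c12 | target

**Step count**
Total steps: 4. Longest linear sequence: 4 steps (1 → 2 → 4 → 6 → 8); indole 5 enters unchanged at step 3.

**Steps most likely to fail**

Step 3 (key arylation). Coordination of the aminopyrimidine nitrogens to copper may stall turnover. The amino group of one iodonium ion may be N-arylated by another. Attack at the peri-hindered C3 may become slow enough for C7 arylation or mesityl transfer to compete. The fallback is a Suzuki–Miyaura union, setting out from 5 and using iodide 2 as the partner. Indole 5 would be iodinated at C3 (NIS, DMF, 0 °C) to 6-bromo-3-iodo-4-methoxy-1H-indole F1. N-protection (Boc2O, DMAP, MeCN) would give tert-butyl 6-bromo-3-iodo-4-methoxyindole-1-carboxylate F2. Iodine–magnesium exchange selective for C–I over C–Br (iPrMgCl·LiCl, THF, −40 °C), then 2-isopropoxy-4,4,5,5-tetramethyl-1,3,2-dioxaborolane, would give tert-butyl 6-bromo-4-methoxy-3-(4,4,5,5-tetramethyl-1,3,2-dioxaborolan-2-yl)indole-1-carboxylate F3. Coupling of F3 with 2 (Pd(dppf)Cl2, K3PO4, dioxane/water, 50 °C) relies on zerovalent palladium inserting into the C5–I bond faster than into either C–Br bond, and should give tert-butyl 3-(4-amino-2-bromopyrimidin-5-yl)-6-bromo-4-methoxyindole-1-carboxylate F4. Removal of the carbamate (TFA, CH2Cl2, 0 °C) returns to the route at 6.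

Step 2 (iodonium formation). Oxidation of the protonated, electron-poor iodide at iodine may be slow, and the peracid may over-oxidise the amino group or ring nitrogens. The fallback swaps the roles of the partners and avoids the peracid. It sets out from 1 and treats it with commercial (diacetoxyiodo)mesitylene and TfOH in 2,2,2-trifluoroethanol at 0 °C to rt. The mesityl trivalent-iodine electrophile should then substitute the C5–H of 1 directly by SEAr. The route is rejoined at 4, and no compound outside the list is made (F0).

Step 4 (demethylation). The three basic nitrogens may sequester BBr3 and leave cleavage incomplete. The acidic medium may degrade the electron-rich 4-hydroxyindole. The C2–Br bond may be hydrolysed during acidic aqueous work-up. The fallback moves the ether cleavage to the robust starting indole and changes the protecting group. From 5, BBr3 (CH2Cl2, −78 to 0 °C) would give 6-bromo-1H-indol-4-ol F5. O-acetylation (Ac2O, pyridine, CH2Cl2, 0 °C) would give 6-bromo-1H-indol-4-yl acetate F6. Arylation of F6 with 4 under the step 3 conditions would give 3-(4-amino-2-bromopyrimidin-5-yl)-6-bromo-1H-indol-4-yl acetate F7. Methanolysis with catalytic K2CO3 in MeOH at 0 °C, too mild for substitution at C2–Br, arrives at 8.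

Further compounds
F0 | step 2 | none | none
F1 | step 3 | 6-bromo-3-iodo-4-methoxy-1H-indole | COc1cc(Br)cc2[nH]cc(I)c12
F2 | step 3 | tert-butyl 6-bromo-3-iodo-4-methoxyindole-1-carboxylate | COc1cc(Br)cc2c1c(I)cn2C(=O)OC(C)(C)C
F3 | step 3 | tert-butyl 6-bromo-4-methoxy-3-(4,4,5,5-tetramethyl-1,3,2-dioxaborolan-2-yl)indole-1-carboxylate | COc1cc(Br)cc2c1c(B1OC(C)(C)C(C)(C)O1)cn2C(=O)OC(C)(C)C
F4 | step 3 | tert-butyl 3-(4-amino-2-bromopyrimidin-5-yl)-6-bromo-4-methoxyindole-1-carboxylate | COc1cc(Br)cc2c1c(-c1cnc(Br)nc1N)cn2C(=O)OC(C)(C)C
F5 | step 4 | 6-bromo-1H-indol-4-ol | Oc1cc(Br)cc2[nH]ccc12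
F6 | step 4 | 6-bromo-1H-indol-4-yl acetate | CC(=O)Oc1cc(Br)cc2[nH]ccc12
F7 | step 4 | 3-(4-amino-2-bromopyrimidin-5-yl)-6-bromo-1H-indol-4-yl acetate | CC(=O)Oc1cc(Br)cc2[nH]cc(-c3cnc(Br)nc3N)c12
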